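Atom labels follow guaiane numbering: ring A is the cyclopentenone C1–C5, ring B is the seven-membered ring C1, C5–C10, and C11 is the carbinol carbon on C7. The retrosynthesis cuts, in order, the acetyl–O11 and propionyl–O8 bonds, the two C11–CH3 bonds (back to a C7 methyl ester), H–C8 (back to a β-keto ester), C4=C5 and C1–C2 of ring A, and last C6–C7 and C9–C10 of ring B.
Enabling feature: ring B bears C11 on C7 and oxygen on the neighbouring C8, has bare methylenes at C6 and C9, one methyl-bearing stereocentre at C10 and an sp2 carbon at C5. This matches a three-carbon siloxyvinyl carbenoid (C7–C8–C9, ester carbon = C11) joined to a four-carbon 2-siloxy-(E)-penta-1,3-diene (C6–C5–C1–C10, terminal methyl = C14).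
Forward: ring B is made first by rhodium-carbenoid cyclopropanation and divinylcyclopropane Cope rearrangement. Ring A is then fused onto C1/C5 by nitroalkene conjugate addition, Nef hydrolysis and aldol condensation.
Stereochemistry: C10 comes from the chiral dirhodium catalyst, relayed through the boat Cope transition state and the E-alkene. C1 comes from attack anti to the C10 methyl and is also the expected thermodynamic epimer. C7 and C8 are set together as the cis pair by enzymatic reduction of the epimerising β-keto ester.
Endgame: the enone is masked as its allylic alcohol while the ester takes up two methyl groups, MnO2 restores it, and the secondary and tertiary alcohols are acylated one after the other.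

Key step: step 4

Assumption: the sense of induction of Rh2(R-PTAD)4 with this diene is inferred by analogy with (E)-1-substituted dienes; if the first run gives the antipodal cycloheptadiene, the equally accessible Rh2(S-PTAD)4 is used and nothing else changes.

Step 1
Reactants: 1 methyl acetoacetate
Product: 2 methyl 2-diazo-3-oxobutanoate
Conditions: p-ABSA, Et3N, MeCN, 0 °C to rt
Reagents that add atoms: 4-acetamidobenzenesulfonyl azide (p-ABSA), CC(=O)Nc1ccc(cc1)S(=O)(=O)N=[N+]=[N-]
Why: Regitz diazo transfer, in which the amine-generated enolate of the 1,3-dicarbonyl attacks the terminal azide nitrogen and the adduct collapses to diazo compound and sulfonamide, is routine for acetoacetates.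

Step 2
Reactants: 2 methyl 2-diazo-3-oxobutanoate
Product: 3 methyl 2-diazo-3-(tert-butyldimethylsilyloxy)but-3-enoate
Conditions: TBSOTf, Et3N, CH2Cl2, 0 °C
Reagents that add atoms: tert-butyldimethylsilyl triflate (TBSOTf), CC(C)(C)[Si](C)(C)OS(=O)(=O)C(F)(F)F
Why: Soft enolisation with O-silylation, in which the silyl triflate activates the acetyl carbonyl and the amine removes a methyl proton, is the standard entry to 3-siloxy vinyldiazoacetates and leaves the diazo group untouched.

Step 3
Reactants: 4 (E)-pent-3-en-2-one
Product: 5 (E)-2-(triethylsilyloxy)penta-1,3-diene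
Conditions: TESOTf, Et3N, Et2O, 0 °C
Reagents that add atoms: triethylsilyl triflate (TESOTf), CC[Si](CC)(CC)OS(=O)(=O)C(F)(F)F
Why: Kinetic enol silylation of an enone, in which the O-silylated carbonyl loses the accessible α'-methyl proton, should give the cross-conjugated 2-siloxy diene with the E-alkene unchanged.

Step 4
Reactants: 3 methyl 2-diazo-3-(tert-butyldimethylsilyloxy)but-3-enoate, 5 (E)-2-(triethylsilyloxy)penta-1,3-diene
Product: 7 methyl (4S)-2-(tert-butyldimethylsilyloxy)-4-methyl-6-(triethylsilyloxy)cyclohepta-1,5-diene-1-carboxylate, via cis-divinylcyclopropane 6 (not isolated)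
Conditions: Rh2(R-PTAD)4 (dirhodium tetrakis[(R)-(1-adamantyl)(N-phthalimido)acetate], 1 mol %), 5 (2 equiv), hexanes, −26 °C to rt, slow addition of 3; filtration through Et3N-deactivated SiO2
Reagents that add atoms: none
Why: Loss of N2 from 3 at the dirhodium core gives a donor/acceptor vinylcarbenoid whose carbene carbon (C7) adds in a concerted, asynchronous way across the terminal C6=C5 enol-ether bond of 5 to give cis-divinylcyclopropane 6, which at or below room temperature undergoes a [3,3] shift through the endo-boat transition state (C9–C10 forms, C5–C7 breaks). The closest known reaction type is the tandem cyclopropanation/Cope rearrangement (formal [4+3] cycloaddition) of siloxyvinyl diazoacetates with acyclic dienes, 2-siloxy dienes included, under chiral dirhodium tetracarboxylates. The transient three-membered ring closes by [2+1] carbene transfer, and ring B (C5–C6–C7–C8–C9–C10–C1) closes by strain-releasing sigmatropic ring expansion rather than by end-to-end cyclisation. The two cyclopropane centres (C7 and C5) are set by the chiral catalyst, which selects the alkene face, and by the usual preference of the alkenyl substituent of the trapped alkene to lie cis to the vinyl group of the carbenoid; both vanish in the Cope step, and their information passes stereospecifically to C10, the only stereocentre of 7, through the boat geometry and the E-propenyl group. The step needs site selectivity, secured because the electron-rich 1,1-disubstituted alkene reacts while such bulky carbenoids leave trans-1,2-disubstituted alkenes alone; it also needs carbenoid-site rather than vinylogous attack, favoured by the 3-siloxy group and the hydrocarbon solvent, and enantiofacial selectivity, which rests on the catalyst.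

Step 5
Reactants: 8 2-nitrobutan-1-ol
Product: 9 2-nitrobut-1-ene
Conditions: phthalic anhydride, 150–180 °C, reduced pressure, product distilled out as formed
Reagents that add atoms: none
Why: Thermal dehydration of a β-nitro alcohol through its hydrogen phthalate is the standard preparation of 2-nitroalkenes, and continuous distillation limits polymerisation.

Step 6
Reactants: 7 methyl (4S)-2-(tert-butyldimethylsilyloxy)-4-methyl-6-(triethylsilyloxy)cyclohepta-1,5-diene-1-carboxylate, 9 2-nitrobut-1-ene
Product: 11 methyl (4S,5R)-2-hydroxy-4-methyl-6-oxo-5-(2-oxobutyl)cyclohept-1-ene-1-carboxylate, via silyl nitronate 10 (not isolated)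
Conditions: SnCl4 (1.1 equiv), CH2Cl2, −78 °C; then H2O, reflux; then 1 M HCl, THF, rt
Reagents that add atoms: water, O
Why: In this Lewis-acid-mediated Mukaiyama–Michael addition to a nitroalkene followed by Nef hydrolysis of the nitronate (the classical 1,4-diketone synthesis), only the simple C5 enol ether should be nucleophilic enough at −78 °C because the C8 enol ether is deactivated by its ester, the bond forms regiospecifically at C1 with the electrophile approaching anti to the adjacent C10 methyl to set C1 as R, and the acidic aqueous phase also cleaves the TBS enol ether to free the β-keto ester.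

Step 7
Reactants: 11 methyl (4S,5R)-2-hydroxy-4-methyl-6-oxo-5-(2-oxobutyl)cyclohept-1-ene-1-carboxylate
Product: 13 methyl (8S,8aR)-6-hydroxy-3,8-dimethyl-2-oxo-1,2,4,7,8,8a-hexahydroazulene-5-carboxylate, via aldol adduct 12 (not isolated)
Conditions: NaOMe (2.5 equiv), MeOH, 0 to 50 °C; AcOH quench
Reagents that add atoms: none
Why: In this base-mediated intramolecular aldol condensation of a 1,4-diketone (cyclopentenone annulation) the β-keto ester is parked as its enolate and so shielded from attack and retro-Claisen cleavage, the ethyl ketone enolises at C4 and closes ring A on the C5 ketone in a 5-exo-trig manner, irreversible dehydration gives the tetrasubstituted enone, and the epimerisable C1 is expected to remain as the more stable epimer with C2 trans to the C10 methyl.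

Step 8
Reactants: 13 methyl (8S,8aR)-6-hydroxy-3,8-dimethyl-2-oxo-1,2,4,7,8,8a-hexahydroazulene-5-carboxylate
Product: 14 methyl (5S,6R,8S,8aR)-6-hydroxy-3,8-dimethyl-2-oxo-1,2,4,5,6,7,8,8a-octahydroazulene-5-carboxylate
Conditions: (R)-selective NADPH-dependent ketoreductase from a commercial panel, NADP+ (cat.), i-PrOH, phosphate buffer pH 7, DMSO (5 vol %), 30 °C
Reagents that add atoms: none
Why: In this enzymatic dynamic reductive kinetic resolution of a 2-oxocycloalkanecarboxylate, C7 epimerises rapidly through the enol at neutral pH while the enzyme accepts one C7 epimer and delivers hydride to one face of C8 (the face anti to the C10 methyl), which should give the cis (C7 S, C8 R) hydroxy ester and leave the hindered conjugated C3 ketone alone.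

Step 9
Reactants: 14 methyl (5S,6R,8S,8aR)-6-hydroxy-3,8-dimethyl-2-oxo-1,2,4,5,6,7,8,8a-octahydroazulene-5-carboxylate
Product: 15 methyl (5S,6R,8S,8aR)-2,6-dihydroxy-3,8-dimethyl-1,2,4,5,6,7,8,8a-octahydroazulene-5-carboxylate (carbinol C3 of guaiane numbering unassigned)
Conditions: NaBH4, CeCl3·7H2O, MeOH, −20 °C
Reagents that add atoms: none
Why: Luche reduction gives clean 1,2-reduction of the enone without touching the ester, which masks C3 against the Grignard reagent, and the configuration of the new carbinol is irrelevant because step 11 erases it.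

Step 10
Reactants: 15 methyl (5S,6R,8S,8aR)-2,6-dihydroxy-3,8-dimethyl-1,2,4,5,6,7,8,8a-octahydroazulene-5-carboxylate
Product: 16 (5S,6R,8S,8aR)-5-(2-hydroxypropan-2-yl)-3,8-dimethyl-1,2,4,5,6,7,8,8a-octahydroazulene-2,6-diol (carbinol C3 of guaiane numbering unassigned)
Conditions: MeMgBr (8 equiv), THF, 0 °C to rt; aq NH4Cl
Reagents that add atoms: methylmagnesium bromide, C[Mg]Br
Why: In this double Grignard addition to an ester the two hydroxyls are first converted into magnesium alkoxides, the C8 alkoxide chelates and activates the neighbouring ester, and the intermediate methyl ketone is consumed faster than it enolises, so C7 should keep its configuration, as is usual for β-hydroxy esters giving 1,3-diols.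

Step 11
Reactants: 16 (5S,6R,8S,8aR)-5-(2-hydroxypropan-2-yl)-3,8-dimethyl-1,2,4,5,6,7,8,8a-octahydroazulene-2,6-diol
Product: 17 (5S,6R,8S,8aR)-6-hydroxy-5-(2-hydroxypropan-2-yl)-3,8-dimethyl-4,5,6,7,8,8a-hexahydroazulen-2(1H)-one
Conditions: MnO2 (activated, excess), CH2Cl2, rt
Reagents that add atoms: none
Why: Allylic oxidation with MnO2 is chemoselective for the cyclopentenol and should leave the saturated secondary C8 alcohol and the tertiary C11 alcohol unchanged.

Step 12
Reactants: 17 (5S,6R,8S,8aR)-6-hydroxy-5-(2-hydroxypropan-2-yl)-3,8-dimethyl-4,5,6,7,8,8a-hexahydroazulen-2(1H)-one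
Product: 18 (5S,6R,8S,8aR)-5-(2-hydroxypropan-2-yl)-3,8-dimethyl-2-oxo-1,2,4,5,6,7,8,8a-octahydroazulen-6-yl propanoate
Conditions: (EtCO)2O (1.3 equiv), pyridine, DMAP (cat.), CH2Cl2, 0 °C to rt
Reagents that add atoms: propionic anhydride, CCC(=O)OC(=O)CC
Why: DMAP-catalysed acyl transfer discriminates on steric grounds, so the secondary C8 alcohol should be esterified while the tertiary C11 alcohol stays free under these mild conditions.

Step 13
Reactants: 18 (5S,6R,8S,8aR)-5-(2-hydroxypropan-2-yl)-3,8-dimethyl-2-oxo-1,2,4,5,6,7,8,8a-octahydroazulen-6-yl propanoate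
Product: 19 (5S,6R,8S,8aR)-5-(2-acetoxypropan-2-yl)-3,8-dimethyl-2-oxo-1,2,4,5,6,7,8,8a-octahydroazulen-6-yl propanoate (CNP0288556.1)
Conditions: Ac2O, Sc(OTf)3 (5 mol %), MeCN, −20 °C
Reagents that add atoms: acetic anhydride, CC(=O)OC(C)=O
Why: Lewis-acid-catalysed acylation with an anhydride generates a highly electrophilic acyl donor, so O-acetylation of the tertiary alcohol at low temperature should outrun ionisation of the C11–O bond and propionyl migration, and no stereocentre is touched.

Compound list
1 | methyl acetoacetate | COC(=O)CC(C)=O | starting material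
2 | methyl 2-diazo-3-oxobutanoate | COC(=O)C(=[N+]=[N-])C(C)=O | intermediate
3 | methyl 2-diazo-3-(tert-butyldimethylsilyloxy)but-3-enoate | COC(=O)C(=[N+]=[N-])C(=C)O[Si](C)(C)C(C)(C)C | intermediate
4 | (E)-pent-3-en-2-one | C/C=C/C(C)=O | starting material
5 | (E)-2-(triethylsilyloxy)penta-1,3-diene | C=C(O[Si](CC)(CC)CC)/C=C/C | intermediate
6 | methyl (1R,2S)-1-[1-(tert-butyldimethylsilyloxy)ethenyl]-2-[(E)-prop-1-enyl]-2-(triethylsilyloxy)cyclopropane-1-carboxylate (cis-divinylcyclopropane, not isolated) | COC(=O)[C@@]1(C(=C)O[Si](C)(C)C(C)(C)C)C[C@]1(O[Si](CC)(CC)CC)/C=C/C | intermediate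
7 | methyl (4S)-2-(tert-butyldimethylsilyloxy)-4-methyl-6-(triethylsilyloxy)cyclohepta-1,5-diene-1-carboxylate | COC(=O)C1=C(O[Si](C)(C)C(C)(C)C)C[C@H](C)C=C(O[Si](CC)(CC)CC)C1 | intermediate
8 | 2-nitrobutan-1-ol (racemic, stereocentre lost in step 5) | CCC(CO)[N+](=O)[O-] | starting material
9 | 2-nitrobut-1-ene | CCC(=C)[N+](=O)[O-] | intermediate
10 | triethylsilyl nitronate of methyl (4S,5R)-2-(tert-butyldimethylsilyloxy)-4-methyl-5-(2-nitrobutyl)-6-oxocyclohept-1-ene-1-carboxylate (not isolated) | COC(=O)C1=C(O[Si](C)(C)C(C)(C)C)C[C@H](C)[C@@H](CC(CC)=[N+]([O-])O[Si](CC)(CC)CC)C(=O)C1 | intermediate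
11 | methyl (4S,5R)-2-hydroxy-4-methyl-6-oxo-5-(2-oxobutyl)cyclohept-1-ene-1-carboxylate (β-keto ester drawn as enol) | COC(=O)C1=C(O)C[C@H](C)[C@@H](CC(=O)CC)C(=O)C1 | intermediate
12 | methyl (8S,8aR)-3a,6-dihydroxy-3,8-dimethyl-2-oxo-1,2,3,3a,4,7,8,8a-octahydroazulene-5-carboxylate (aldol adduct, the two new centres unassigned, not isolated) | COC(=O)C1=C(O)C[C@H](C)[C@H]2CC(=O)C(C)C2(O)C1 | intermediate
13 | methyl (8S,8aR)-6-hydroxy-3,8-dimethyl-2-oxo-1,2,4,7,8,8a-hexahydroazulene-5-carboxylate (β-keto ester drawn as enol) | COC(=O)C1=C(O)C[C@H](C)[C@H]2CC(=O)C(C)=C2C1 | intermediate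
14 | methyl (5S,6R,8S,8aR)-6-hydroxy-3,8-dimethyl-2-oxo-1,2,4,5,6,7,8,8a-octahydroazulene-5-carboxylate | O[C@@H]1C[C@H](C)[C@H]2CC(=O)C(C)=C2C[C@@H]1C(=O)OC | intermediate
15 | methyl (5S,6R,8S,8aR)-2,6-dihydroxy-3,8-dimethyl-1,2,4,5,6,7,8,8a-octahydroazulene-5-carboxylate (allylic carbinol unassigned) | O[C@@H]1C[C@H](C)[C@H]2CC(O)C(C)=C2C[C@@H]1C(=O)OC | intermediate
16 | (5S,6R,8S,8aR)-5-(2-hydroxypropan-2-yl)-3,8-dimethyl-1,2,4,5,6,7,8,8a-octahydroazulene-2,6-diol (allylic carbinol unassigned) | O[C@@H]1C[C@H](C)[C@H]2CC(O)C(C)=C2C[C@@H]1C(C)(C)O | intermediate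
17 | (5S,6R,8S,8aR)-6-hydroxy-5-(2-hydroxypropan-2-yl)-3,8-dimethyl-4,5,6,7,8,8a-hexahydroazulen-2(1H)-one | O[C@@H]1C[C@H](C)[C@H]2CC(=O)C(C)=C2C[C@@H]1C(C)(C)O | intermediate
18 | (5S,6R,8S,8aR)-5-(2-hydroxypropan-2-yl)-3,8-dimethyl-2-oxo-1,2,4,5,6,7,8,8a-octahydroazulen-6-yl propanoate | CCC(=O)O[C@@H]1C[C@H](C)[C@H]2CC(=O)C(C)=C2C[C@@H]1C(C)(C)O | intermediate
19 | (5S,6R,8S,8aR)-5-(2-acetoxypropan-2-yl)-3,8-dimethyl-2-oxo-1,2,4,5,6,7,8,8a-octahydroazulen-6-yl propanoate (CNP0288556.1) | CCC(=O)O[C@@H]1C[C@H](C)[C@H]2CC(=O)C(C)=C2C[C@@H]1C(C)(C)OC(C)=O | target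

Total step count: 13.
Longest linear sequence: 11 steps (1 → 2 → 3 → 7 → 11 → 13 → 14 → 15 → 16 → 17 → 18 → 19).

Steps most likely to fail

Step 8.
- **What may go wrong:** the bicyclic substrate may not be accepted by the enzymes screened, or hydride may be delivered to the wrong carbonyl face or to the wrong C7 epimer.
- **Fallback (chelate and substrate control instead of enzyme control):** setting out from 13, Zn(BH4)2 in Et2O/CH2Cl2 at −78 to −20 °C reduces the zinc-chelated keto tautomer. The chelate holds ester and ketone coplanar, so hydride enters C8 from the side of H7, which gives the cis pair. Of the two interconverting C7 epimers, the one that can be attacked anti to the C10 methyl should react faster.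
- **Return to the route:** partial 1,2-reduction at C3 does no harm, because the crude product goes straight through the conditions of step 9. The route is rejoined at 15, where minor diastereomers are removed by chromatography. This detour makes no compound outside the list (entry F0).

Step 6.
- **What may go wrong:** the triethylsilyl enol ether may be protodesilylated before the C–C bond forms, which loses the regiochemical handle. The Lewis acid may desilylate C8, after which C7 attacks the nitroalkene. Compound 9 may polymerise, or the nitronate may hydrolyse incompletely.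
- **Fallback (radical instead of polar formation of C1–C2, without Lewis acid or Nef step):** setting out from 7, irradiation with blue light in the presence of 1-bromobutan-2-one, fac-Ir(ppy)3 (1 mol %) and 2,6-lutidine in MeCN at rt generates the electrophilic 2-oxobutyl radical. This radical adds to the C1 terminus of the electron-rich C5 enol ether and leaves the tetrasubstituted, ester-conjugated C7=C8 bond alone. Oxidation of the α-siloxy radical and loss of the silyl group should give methyl (4S,5R)-2-(tert-butyldimethylsilyloxy)-4-methyl-6-oxo-5-(2-oxobutyl)cyclohept-1-ene-1-carboxylate F1.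
- **Return to the route:** 1 M HCl in THF removes the remaining silyl group and the route is rejoined at 11.

Step 4.
- **What may go wrong:** enantiofacial discrimination on a 1,1-disubstituted enol ether may be insufficient. Some trans-divinylcyclopropane may form, and its thermal isomerisation would erode optical purity. The enol ether may also attack the carbenoid terminus in a vinylogous sense.
- **Fallback (same ring construction, but C10 set by asymmetric conjugate addition instead of by the carbenoid step):** the fallback sets out from 3.
  - Methyl vinyl ketone is silylated (TESOTf, Et3N, Et2O, 0 °C) to 2-(triethylsilyloxy)buta-1,3-diene F2.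
  - With 3 and dirhodium tetraoctanoate in hexanes, F2 undergoes the same cyclopropanation/Cope sequence to give the achiral methyl 2-(tert-butyldimethylsilyloxy)-6-(triethylsilyloxy)cyclohepta-1,5-diene-1-carboxylate F3.
  - Saegusa–Ito oxidation of the simple enol ether (Pd(OAc)2, MeCN, rt) gives methyl 2-(tert-butyldimethylsilyloxy)-6-oxocyclohepta-1,4-diene-1-carboxylate F4.
- **Return to the route:** addition of Me2Zn to C10 is catalysed by Cu(OTf)2 and a BINOL-derived bis(1-phenylethyl)amine phosphoramidite, with the ligand antipode chosen for S at C10. Trapping of the zinc enolate with TESOTf regenerates the regiodefined enol ether, and the route is rejoined at 7.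

Further compounds
F0 | step 8 | none | none
F1 | step 6 | methyl (4S,5R)-2-(tert-butyldimethylsilyloxy)-4-methyl-6-oxo-5-(2-oxobutyl)cyclohept-1-ene-1-carboxylate | COC(=O)C1=C(O[Si](C)(C)C(C)(C)C)C[C@H](C)[C@@H](CC(=O)CC)C(=O)C1
F2 | step 4 | 2-(triethylsilyloxy)buta-1,3-diene | C=CC(=C)O[Si](CC)(CC)CC
F3 | step 4 | methyl 2-(tert-butyldimethylsilyloxy)-6-(triethylsilyloxy)cyclohepta-1,5-diene-1-carboxylate (achiral) | COC(=O)C1=C(O[Si](C)(C)C(C)(C)C)CCC=C(O[Si](CC)(CC)CC)C1
F4 | step 4 | methyl 2-(tert-butyldimethylsilyloxy)-6-oxocyclohepta-1,4-diene-1-carboxylate (achiral) | COC(=O)C1=C(O[Si](C)(C)C(C)(C)C)CC=CC(=O)C1
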